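**Retrosynthetic overview**

1. No ring is built: the arene is bought as veratrole (1) and joined to succinic anhydride (2) by Friedel–Crafts acylation, giving keto acid 3.
2. The quinone ring is bought intact as C2v-symmetric 2,6-dimethoxy-1,4-benzoquinone (4), which already carries both methoxy groups and the final oxidation level.
3. Key disconnection: the quinone C3–CH2 bond. Acid 3 loses CO2 to give the β-keto alkyl radical 5, which adds to one of the two equivalent C–H positions of 4 (adduct radical 6) and so desymmetrises it; re-oxidation in the same flask gives evelynin (7).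
4. Order: aryl ketone first, quinone–alkyl bond last; two steps, no protecting groups, no separate redox adjustment.

Assumption: evelynin has no stereocentre and no stereogenic double bond (it is achiral), so no stereocontrol is needed; 4 is taken as a commercial material.

**Route**

Step 1
Reactants: 1 veratrole (1,2-dimethoxybenzene); 2 succinic anhydride
Product: 3 4-(3,4-dimethoxyphenyl)-4-oxobutanoic acid
Conditions: AlCl3 (2.2 equiv), CH2Cl2, 0 °C → rt; then ice/2 M HCl
Reagents that add atoms: none
Why: Friedel–Crafts acylation (Haworth succinoylation), in which the AlCl3-activated anhydride attacks veratrole para to a methoxy group (C4 and C5 are equivalent, so one regioisomer forms), the resulting aryl ketone is deactivated towards a second acylation, and keeping the mixture at or below room temperature avoids AlCl3 cleavage of the methyl ethers; no stereocentre is formed.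

Step 2
Reactants: 3 4-(3,4-dimethoxyphenyl)-4-oxobutanoic acid; 4 2,6-dimethoxy-1,4-benzoquinone
Product: 7 evelynin, via β-keto alkyl radical 5 (not isolated), via quinone adduct radical 6 (not isolated)
Conditions: 3 (1.0 equiv), 4 (2.0 equiv), AgNO3 (20 mol%), (NH4)2S2O8 (1.5 equiv, slow addition), MeCN/H2O 1:1, 65 °C
Reagents that add atoms: none
Why: Jacobsen–Torssell (Minisci-type) silver-catalysed oxidative decarboxylation, in which Ag(II) formed from Ag(I)/persulfate oxidises the carboxylate of 3, loss of CO2 gives the nucleophilic primary radical 5, this adds to one of the two symmetry-equivalent unsubstituted ring carbons (C3/C5) of the electron-poor quinone 4 to give the captodatively stabilised radical 6, and one-electron oxidation with loss of H+ restores the quinone; the excess of 4 and the lower electrophilicity and greater hindrance of 7 hold back a second alkylation, and no stereocentre is formed.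

**Compound list**

1 | veratrole (1,2-dimethoxybenzene) | COc1ccccc1OC | starting material
2 | succinic anhydride | O=C1CCC(=O)O1 | starting material
3 | 4-(3,4-dimethoxyphenyl)-4-oxobutanoic acid | OC(=O)CCC(=O)c1ccc(OC)c(OC)c1 | intermediate
4 | 2,6-dimethoxy-1,4-benzoquinone (2,6-dimethoxycyclohexa-2,5-diene-1,4-dione) | COC1=CC(=O)C=C(OC)C1=O | starting material
5 | β-keto alkyl radical: 3-(3,4-dimethoxyphenyl)-3-oxopropyl radical (primary C-centred radical) | [CH2]CC(=O)c1ccc(OC)c(OC)c1 | intermediate
6 | quinone adduct radical: 4 with the side chain and H on C3 (sp3) and the unpaired electron on C2, which bears OMe and is α to the C1 carbonyl | COC1=CC(=O)C(CCC(=O)c2ccc(OC)c(OC)c2)[C](OC)C1=O | intermediate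
7 | evelynin: 2,6-dimethoxy-3-[3-(3,4-dimethoxyphenyl)-3-oxopropyl]cyclohexa-2,5-diene-1,4-dione (achiral) | COC1=CC(=O)C(CCC(=O)c2ccc(OC)c(OC)c2)=C(OC)C1=O | target

**Step count**

Total steps: 2. Longest linear sequence: 2 (1 → 3 → 7; 4 enters in step 2).

**Steps most likely to fail**

The route has only two steps, so both are ranked here rather than three.

Most likely to fail: step 2. This acid/quinone pair is untested in this reaction class, and there are four concerns:
- 4 is among the least electrophilic quinones, so radical capture may be slow.
- Sulfate radical anion can attack the dimethoxyaryl ring.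
- 7 can be alkylated again at C5.
- Hot acidic water may slowly hydrolyse the methoxyquinone.

The fallback replaces the radical C–H alkylation by a polar arene alkylation followed by late oxidation; it sets out from 1 and comes back at 7. Veratrole 1 is acylated with 3-chloropropanoyl chloride (ClCCC(Cl)=O; AlCl3, CH2Cl2, 0 °C) to 3-chloro-1-(3,4-dimethoxyphenyl)propan-1-one F1. Et3N in CH2Cl2 at rt eliminates HCl to give the aryl vinyl ketone 1-(3,4-dimethoxyphenyl)prop-2-en-1-one F2, used crude. Commercial 1,2,3,5-tetramethoxybenzene (COc1cc(OC)c(OC)c(OC)c1, 2–3 equiv) is then added to F2 in a Friedel–Crafts conjugate addition (Sc(OTf)3 10 mol%, MeCN, rt); its two free positions are equivalent, so only 1-(3,4-dimethoxyphenyl)-3-(2,3,4,6-tetramethoxyphenyl)propan-1-one F3 can form. Ceric ammonium nitrate (2.5 equiv, MeCN/H2O, 0 °C) oxidatively demethylates the para-related 3- and 6-methoxy groups of the electron-rich ring, leaving the deactivated aryl ketone ring untouched, and gives 7.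

Second: step 1. If the mixture warms, AlCl3 can cleave the methyl ether para to the new ketone, and aluminium emulsions can cost material on work-up. The fallback replaces electrophilic aromatic substitution by acylation of an aryl nucleophile with no Lewis acid; it sets out from 1 and comes back at 3. Veratrole 1 is brominated para to a methoxy group (NBS, MeCN, rt) to 4-bromo-1,2-dimethoxybenzene F4. Magnesium in THF converts this to (3,4-dimethoxyphenyl)magnesium bromide F5. F5 is added slowly to excess succinic anhydride 2 (1.5 equiv, THF, −78 → 0 °C, inverse addition to suppress double addition), and acidic work-up gives keto acid 3.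

**Further compounds**

F1 | step 2 | 3-chloro-1-(3,4-dimethoxyphenyl)propan-1-one | ClCCC(=O)c1ccc(OC)c(OC)c1
F2 | step 2 | 1-(3,4-dimethoxyphenyl)prop-2-en-1-one | C=CC(=O)c1ccc(OC)c(OC)c1
F3 | step 2 | 1-(3,4-dimethoxyphenyl)-3-(2,3,4,6-tetramethoxyphenyl)propan-1-one | COc1cc(OC)c(CCC(=O)c2ccc(OC)c(OC)c2)c(OC)c1OC
F4 | step 1 | 4-bromo-1,2-dimethoxybenzene | Brc1ccc(OC)c(OC)c1
F5 | step 1 | (3,4-dimethoxyphenyl)magnesium bromide | Br[Mg]c1ccc(OC)c(OC)c1
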